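The cyclopentenone ring (atoms C8 to C12) is cut at the C8–C12 and C9–C10 bonds: C10–C13 are the four carbons of succinaldehyde, and C9 with C8 come from a nitroalkene that already carries the whole C1–C7 chain with its 5Z alkene. An amine-catalysed Michael addition followed by base-induced nitroaldol closure should form both bonds and the five-membered ring in one flask, fix C8 by catalyst control and C12 (trans) by equilibration, and leave C13 as a formyl handle for the lower chain, with the C9 nitro and C10 hydroxy groups as the latent C9 ketone and C10=C11 alkene. The precursors are fresh succinaldehyde and methyl (5Z,8E)-9-nitronona-5,8-dienoate.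

Key step: step 7

Numbering: atoms carry prostanoic acid numbers (C1 ester carbon, C5=C6, ring C8–C12, C13=C14, C15 acetoxy carbon); the target is (8R,12S,15S), 5Z,13E.
Assumption: C8 of 7 and C9/C10 of 12, 13 and 15–17 form as mixtures that are erased in steps 5 and 10, so they are drawn without descriptors; the ring product of step 7 is a 4-hydroxy-3-nitro-2-alkenylcyclopentane-1-carbaldehyde, with the nitro group on the carbon next to C8.

Step 1
Reactants: 1 (4-carboxybutyl)triphenylphosphonium bromide; 2 3-[(tert-butyldimethylsilyl)oxy]propanal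
Product: 3 (5Z)-8-[(tert-butyldimethylsilyl)oxy]oct-5-enoic acid
Conditions: NaN(SiMe3)2 (2.1 equiv), THF, 0 °C; then 2, −78 °C → rt; aq. HCl to pH 4, 0 °C
Reagents that add atoms: none
Why: Wittig olefination of a lithium-free, non-stabilised ylide (as its carboxylate) with an unhindered aldehyde at low temperature is kinetically controlled and should give the 5Z alkene; no stereocentre is formed.

Step 2
Reactants: 3 (5Z)-8-[(tert-butyldimethylsilyl)oxy]oct-5-enoic acid
Product: 4 methyl (5Z)-8-hydroxyoct-5-enoate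
Conditions: HCl (1.25 M in MeOH), 0 °C → rt
Reagents that add atoms: methanol, CO
Why: Fischer esterification in acidic methanol, which methanolyses the primary silyl ether at the same time, should give the hydroxy ester in one operation and leave the isolated Z alkene alone.

Step 3
Reactants: 4 methyl (5Z)-8-hydroxyoct-5-enoate
Product: 5 methyl (5Z)-8-oxooct-5-enoate
Conditions: Dess–Martin periodinane, NaHCO3, CH2Cl2, 0 °C; used crude at once
Reagents that add atoms: none
Why: Dess–Martin oxidation under bicarbonate buffer is the usual non-basic, non-acidic way to a Z β,γ-unsaturated aldehyde without migration of the alkene into conjugation.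

Step 4
Reactants: 5 methyl (5Z)-8-oxooct-5-enoate; 6 nitromethane
Product: 7 methyl (5Z)-8-hydroxy-9-nitronon-5-enoate (racemic at C8)
Conditions: 6 (10 equiv), 1,1,3,3-tetramethylguanidine (5 mol%), THF, 0 °C; AcOH quench
Reagents that add atoms: none
Why: Henry (nitroaldol) reaction in which the large excess of nitromethane holds the base as weakly basic nitronate, so addition to the unhindered formyl group should outrun enolisation at C7; the C8 carbinol centre forms as a racemate and is removed in step 5.

Step 5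
Reactants: 7 methyl (5Z)-8-hydroxy-9-nitronon-5-enoate
Product: 8 methyl (5Z,8E)-9-nitronona-5,8-dienoate
Conditions: N,N'-dicyclohexylcarbodiimide (1.2 equiv), CuCl (5 mol%), Et2O, rt, dark; filter; store at −20 °C and use within hours
Reagents that add atoms: none
Why: Carbodiimide dehydration of a β-nitro alcohol (CuCl-catalysed O-alkylisourea formation, then loss of the urea across the acidic C9–H) needs no amine base, so it should give the more stable E nitroalkene without moving the C7 hydrogens.

Step 6
Reactants: 9 2,5-dimethoxytetrahydrofuran (cis/trans mixture)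
Product: 10 succinaldehyde (butanedial)
Conditions: H2O, 90 °C; distil off MeOH/H2O; extract (CH2Cl2); distil under reduced pressure; use fresh
Reagents that add atoms: water, O
Why: Hydrolysis of the cyclic bis-acetal in hot water with removal of methanol is the standard preparation of the monomeric dialdehyde, which is distilled and used at once because it oligomerises on standing.

Step 7
Reactants: 8 methyl (5Z,8E)-9-nitronona-5,8-dienoate; 10 succinaldehyde
Product: 13 methyl (5Z)-7-[(1R,2S)-2-formyl-4-hydroxy-5-nitrocyclopentyl]hept-5-enoate, via syn Michael adduct 11 (not isolated), via cis-formyl cyclopentane 12 (not isolated)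
Conditions: 10 (2 equiv), (S)-2-[diphenyl(trimethylsilyloxy)methyl]pyrrolidine (10 mol%), 4-nitrophenol (10 mol%), MeCN, 0 °C → rt; then iPr2NEt (1.5 equiv), 0 °C; aqueous work-up
Reagents that add atoms: none
Why: The amine condenses with one formyl group of 10 to the E enamine, whose face remote from the diphenyl(silyloxy)methyl group adds through an acyclic synclinal transition state to C8 of 8 (C8–C12 bond) to give the syn adduct 11, and iPr2NEt then forms the C9 nitronate, which attacks the second formyl carbon C10 (C9–C10 bond). The closest known reaction type is the diarylprolinol silyl ether catalysed Michael addition of aldehydes to nitroalkenes followed by intramolecular Henry reaction, a formal (3+2) annulation established for succinaldehyde with simple alkyl nitroalkenes. The cyclopentane ring closes in the 5-exo-trig mode, with the nitronate C=N bond outside the forming ring. C8 is set (R) by the catalyst through the syn topicity of the Michael step, C12 leaves the ring closure cis to the C8 chain (12) and is equilibrated by the amine base through its enol to the more stable trans aldehyde 13, and C9 and C10 arise under substrate control as a mixture of no consequence. The step needs conjugate addition at C8 to be faster than proton loss from the doubly activated C7 methylene and than self-aldolisation of 10: the unsubstituted β-carbon of the E nitroalkene is the only site in 8 that an enamine can attack, the nitrophenol keeps the medium weakly acidic until 8 is consumed, and once C8 is sp3 the C7 hydrogens are merely allylic.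

Step 8
Reactants: 13 methyl (5Z)-7-[(1R,2S)-2-formyl-4-hydroxy-5-nitrocyclopentyl]hept-5-enoate; 14 dimethyl (2-oxoheptyl)phosphonate
Product: 15 methyl (5Z)-7-[(1R,2R)-4-hydroxy-5-nitro-2-[(1E)-3-oxooct-1-en-1-yl]cyclopentyl]hept-5-enoate
Conditions: 14 (1.2 equiv), LiCl, iPr2NEt, MeCN, 0 °C → rt
Reagents that add atoms: none
Why: Horner–Wadsworth–Emmons olefination under Masamune–Roush conditions is mild enough for the β-nitro alcohol and the stabilised phosphonate anion should give the E enone; C12 is already in its thermodynamic trans arrangement and is not at risk.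

Step 9
Reactants: 15 methyl (5Z)-7-[(1R,2R)-4-hydroxy-5-nitro-2-[(1E)-3-oxooct-1-en-1-yl]cyclopentyl]hept-5-enoate
Product: 16 methyl (5Z)-7-[(1R,2R)-4-hydroxy-2-[(1E,3S)-3-hydroxyoct-1-en-1-yl]-5-nitrocyclopentyl]hept-5-enoate
Conditions: (R)-2-methyl-CBS-oxazaborolidine [(R)-1-methyl-3,3-diphenyltetrahydro-1H,3H-pyrrolo[1,2-c][1,3,2]oxazaborole] (0.3 equiv), catecholborane (3 equiv), toluene, −78 °C; MeOH, then aqueous work-up
Reagents that add atoms: none
Why: Corey–Bakshi–Shibata reduction, in which the (R)-oxazaborolidine binds the ketone with the alkenyl group as the large substituent and directs hydride from catecholborane to the face that gives the 15S allylic alcohol, 1,2-selectively and without touching the nitro group, ester or alkenes at −78 °C.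

Step 10
Reactants: 16 methyl (5Z)-7-[(1R,2R)-4-hydroxy-2-[(1E,3S)-3-hydroxyoct-1-en-1-yl]-5-nitrocyclopentyl]hept-5-enoate
Product: 18 methyl (5Z)-7-[(1R,5R)-5-[(1E,3S)-3-acetoxyoct-1-en-1-yl]-2-nitrocyclopent-2-en-1-yl]hept-5-enoate, via bis-acetate 17 (not isolated)
Conditions: Ac2O (4 equiv), 4-(dimethylamino)pyridine (0.2 equiv), pyridine, CH2Cl2, 0 °C → rt
Reagents that add atoms: acetic anhydride, CC(=O)OC(C)=O
Why: Acylation under 4-(dimethylamino)pyridine catalysis turns O15 into the acetate of the target and O10 into a leaving group, and the β-nitro acetate 17 should lose acetic acid by E1cB elimination across the acidic C9–H to the conjugated C9=C10 nitroalkene, which erases the C9 and C10 stereocentres.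

Step 11
Reactants: 18 methyl (5Z)-7-[(1R,5R)-5-[(1E,3S)-3-acetoxyoct-1-en-1-yl]-2-nitrocyclopent-2-en-1-yl]hept-5-enoate
Product: 19 methyl (5Z)-7-[(1R,2S)-2-[(1E,3S)-3-acetoxyoct-1-en-1-yl]-5-oxocyclopent-3-en-1-yl]hept-5-enoate (the target)
Conditions: 1,4-diazabicyclo[2.2.2]octane (2 equiv), O2 (1 atm), MeCN, 0 °C → rt
Reagents that add atoms: dioxygen, O=O
Why: Base-mediated oxidative Nef reaction of a conjugated nitroalkene, in which the amine removes the γ-hydrogen at C11, the allyl nitronate is oxygenated at C9 by O2 and loses nitrite to give the C9 ketone with the alkene now at C10=C11, while the mild base should leave C8 and C12 untouched.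

Compound list
1 | (4-carboxybutyl)triphenylphosphonium bromide | OC(=O)CCCC[P+](c1ccccc1)(c1ccccc1)c1ccccc1.[Br-] | starting material
2 | 3-[(tert-butyldimethylsilyl)oxy]propanal | CC(C)(C)[Si](C)(C)OCCC=O | starting material
3 | (5Z)-8-[(tert-butyldimethylsilyl)oxy]oct-5-enoic acid | CC(C)(C)[Si](C)(C)OCC/C=C\CCCC(=O)O | intermediate
4 | methyl (5Z)-8-hydroxyoct-5-enoate | COC(=O)CCC/C=C\CCO | intermediate
5 | methyl (5Z)-8-oxooct-5-enoate | COC(=O)CCC/C=C\CC=O | intermediate
6 | nitromethane | C[N+](=O)[O-] | starting material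
7 | methyl (5Z)-8-hydroxy-9-nitronon-5-enoate (racemic at C8) | COC(=O)CCC/C=C\CC(O)C[N+](=O)[O-] | intermediate
8 | methyl (5Z,8E)-9-nitronona-5,8-dienoate | COC(=O)CCC/C=C\C/C=C/[N+](=O)[O-] | intermediate
9 | 2,5-dimethoxytetrahydrofuran (cis/trans mixture) | COC1CCC(OC)O1 | starting material
10 | succinaldehyde (butanedial) | O=CCCC=O | intermediate
11 | methyl (5Z,8R,9R)-9-formyl-8-(nitromethyl)-11-oxoundec-5-enoate (syn Michael adduct, not isolated) | COC(=O)CCC/C=C\C[C@@H](C[N+](=O)[O-])[C@H](C=O)CC=O | intermediate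
12 | methyl (5Z)-7-[(1R,2R)-2-formyl-4-hydroxy-5-nitrocyclopentyl]hept-5-enoate (formyl cis to the C8 chain, not isolated) | COC(=O)CCC/C=C\C[C@@H]1[C@H](C=O)CC(O)C1[N+](=O)[O-] | intermediate
13 | methyl (5Z)-7-[(1R,2S)-2-formyl-4-hydroxy-5-nitrocyclopentyl]hept-5-enoate (formyl trans to the C8 chain) | COC(=O)CCC/C=C\C[C@@H]1[C@@H](C=O)CC(O)C1[N+](=O)[O-] | intermediate
14 | dimethyl (2-oxoheptyl)phosphonate | CCCCCC(=O)CP(=O)(OC)OC | starting material
15 | methyl (5Z)-7-[(1R,2R)-4-hydroxy-5-nitro-2-[(1E)-3-oxooct-1-en-1-yl]cyclopentyl]hept-5-enoate | COC(=O)CCC/C=C\C[C@@H]1[C@@H](/C=C/C(=O)CCCCC)CC(O)C1[N+](=O)[O-] | intermediate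
16 | methyl (5Z)-7-[(1R,2R)-4-hydroxy-2-[(1E,3S)-3-hydroxyoct-1-en-1-yl]-5-nitrocyclopentyl]hept-5-enoate | COC(=O)CCC/C=C\C[C@@H]1[C@@H](/C=C/[C@@H](O)CCCCC)CC(O)C1[N+](=O)[O-] | intermediate
17 | methyl (5Z)-7-[(1R,2R)-4-acetoxy-2-[(1E,3S)-3-acetoxyoct-1-en-1-yl]-5-nitrocyclopentyl]hept-5-enoate (not isolated) | COC(=O)CCC/C=C\C[C@@H]1[C@@H](/C=C/[C@@H](OC(C)=O)CCCCC)CC(OC(C)=O)C1[N+](=O)[O-] | intermediate
18 | methyl (5Z)-7-[(1R,5R)-5-[(1E,3S)-3-acetoxyoct-1-en-1-yl]-2-nitrocyclopent-2-en-1-yl]hept-5-enoate | COC(=O)CCC/C=C\C[C@@H]1[C@@H](/C=C/[C@@H](OC(C)=O)CCCCC)CC=C1[N+](=O)[O-] | intermediate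
19 | methyl (5Z)-7-[(1R,2S)-2-[(1E,3S)-3-acetoxyoct-1-en-1-yl]-5-oxocyclopent-3-en-1-yl]hept-5-enoate | CCCCC[C@@H](/C=C/[C@H]1C=CC(=O)[C@@H]1C/C=C\CCCC(=O)OC)OC(C)=O | target

Total step count: 11. Longest linear sequence: 10 (steps 1–5 and 7–11; step 6 is a one-step branch).

Steps most likely to fail

1. Step 7. Proton transfer from the doubly activated C7 methylene of 8 to the amine catalyst or to the enamine may outrun conjugate addition, so that the nitrodiene drifts into conjugated isomers and the annulation stalls. The fallback introduces the 5Z alkene only after the ring is built. It sets out from 2 and 6 and comes back at 16. Nitroaldol addition (catalytic tetramethylguanidine) should give racemic 4-[(tert-butyldimethylsilyl)oxy]-1-nitrobutan-2-ol F1, and carbodiimide dehydration (N,N'-dicyclohexylcarbodiimide, CuCl) tert-butyldimethyl{[(3E)-4-nitrobut-3-en-1-yl]oxy}silane F2, an ordinary alkyl nitroalkene without a doubly activated methylene. With 10 under the conditions of step 7 this should give (1S,2R)-2-{2-[(tert-butyldimethylsilyl)oxy]ethyl}-4-hydroxy-3-nitrocyclopentane-1-carbaldehyde F3. Olefination with 14 as in step 8 would give (1E)-1-[(1R,2R)-2-{2-[(tert-butyldimethylsilyl)oxy]ethyl}-4-hydroxy-3-nitrocyclopentyl]oct-1-en-3-one F4, and reduction as in step 9 (1E,3S)-1-[(1R,2R)-2-{2-[(tert-butyldimethylsilyl)oxy]ethyl}-4-hydroxy-3-nitrocyclopentyl]oct-1-en-3-ol F5. HF·pyridine in THF would free the primary alcohol to give (1E,3S)-1-[(1R,2R)-4-hydroxy-2-(2-hydroxyethyl)-3-nitrocyclopentyl]oct-1-en-3-ol F6. 2,2,6,6-Tetramethylpiperidine-1-oxyl with PhI(OAc)2 would oxidise only that primary alcohol to 2-[(1R,2R)-4-hydroxy-2-[(1E,3S)-3-hydroxyoct-1-en-1-yl]-5-nitrocyclopentyl]acetaldehyde F7. Wittig reaction with an excess of the ylide from 1 (as in step 1; the first equivalent converts the nitro group into its nitronate) would give (5Z)-7-[(1R,2R)-4-hydroxy-2-[(1E,3S)-3-hydroxyoct-1-en-1-yl]-5-nitrocyclopentyl]hept-5-enoic acid F8, and methylation with Me3SiCHN2 in MeOH–toluene returns the route at 16.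

2. Step 4 (step 5 shares the weakness). Under the basic nitroaldol conditions the C5=C6 alkene of 5 may migrate into conjugation with the formyl group through enolisation at C7, after which nitromethane would add in a Michael sense; the same mobility threatens the dehydration. The fallback makes the nitroalkene by selenoxide elimination from the saturated nitroalkane, so that neither a β,γ-unsaturated aldehyde nor a base-exposed skipped nitrodiene occurs. It sets out from 1 and comes back at 8. Wittig reaction as in step 1 with commercial 4-[(tert-butyldimethylsilyl)oxy]butanal should give (5Z)-9-[(tert-butyldimethylsilyl)oxy]non-5-enoic acid F9, and acidic methanol as in step 2 methyl (5Z)-9-hydroxynon-5-enoate F10. Appel iodination (I2, PPh3, imidazole) gives methyl (5Z)-9-iodonon-5-enoate F11, and AgNO2 in Et2O methyl (5Z)-9-nitronon-5-enoate F12. Its nitronate (KOtBu, THF, −78 °C) with PhSeBr gives methyl (5Z)-9-nitro-9-(phenylselanyl)non-5-enoate F13. Oxidation with H2O2 at 0 °C gives methyl (5Z)-9-nitro-9-(phenylseleninyl)non-5-enoate F14, whose syn elimination at room temperature returns the route at 8.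

3. Step 11. Under the basic aerobic conditions the product, whose C12 hydrogen is γ to the enone and doubly allylic, may isomerise further to the C8=C12 dienone, or oxygenation may take place at C11 instead of C9. The fallback reaches the enone without exposing it to amine base. It sets out from 18 and comes back at 19. A reductive Nef reaction with Fe powder in aqueous AcOH should give methyl (5Z)-7-[(1R,2R)-2-[(1E,3S)-3-acetoxyoct-1-en-1-yl]-5-oxocyclopentyl]hept-5-enoate F15. Kinetic deprotonation at the C10 methylene (LiN(iPr)2, Me3SiCl, THF, −78 °C) gives methyl (5Z)-7-[(1R,5R)-5-[(1E,3S)-3-acetoxyoct-1-en-1-yl]-2-[(trimethylsilyl)oxy]cyclopent-2-en-1-yl]hept-5-enoate F16, and Saegusa–Ito dehydrogenation with Pd(OAc)2 in MeCN returns the route at 19.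

Further compounds
F1 | step 7 | 4-[(tert-butyldimethylsilyl)oxy]-1-nitrobutan-2-ol (racemic) | CC(C)(C)[Si](C)(C)OCCC(O)C[N+](=O)[O-]
F2 | step 7 | tert-butyldimethyl{[(3E)-4-nitrobut-3-en-1-yl]oxy}silane | CC(C)(C)[Si](C)(C)OCC/C=C/[N+](=O)[O-]
F3 | step 7 | (1S,2R)-2-{2-[(tert-butyldimethylsilyl)oxy]ethyl}-4-hydroxy-3-nitrocyclopentane-1-carbaldehyde | CC(C)(C)[Si](C)(C)OCC[C@@H]1[C@@H](C=O)CC(O)C1[N+](=O)[O-]
F4 | step 7 | (1E)-1-[(1R,2R)-2-{2-[(tert-butyldimethylsilyl)oxy]ethyl}-4-hydroxy-3-nitrocyclopentyl]oct-1-en-3-one | CC(C)(C)[Si](C)(C)OCC[C@@H]1[C@@H](/C=C/C(=O)CCCCC)CC(O)C1[N+](=O)[O-]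
F5 | step 7 | (1E,3S)-1-[(1R,2R)-2-{2-[(tert-butyldimethylsilyl)oxy]ethyl}-4-hydroxy-3-nitrocyclopentyl]oct-1-en-3-ol | CC(C)(C)[Si](C)(C)OCC[C@@H]1[C@@H](/C=C/[C@@H](O)CCCCC)CC(O)C1[N+](=O)[O-]
F6 | step 7 | (1E,3S)-1-[(1R,2R)-4-hydroxy-2-(2-hydroxyethyl)-3-nitrocyclopentyl]oct-1-en-3-ol | OCC[C@@H]1[C@@H](/C=C/[C@@H](O)CCCCC)CC(O)C1[N+](=O)[O-]
F7 | step 7 | 2-[(1R,2R)-4-hydroxy-2-[(1E,3S)-3-hydroxyoct-1-en-1-yl]-5-nitrocyclopentyl]acetaldehyde | O=CC[C@@H]1[C@@H](/C=C/[C@@H](O)CCCCC)CC(O)C1[N+](=O)[O-]
F8 | step 7 | (5Z)-7-[(1R,2R)-4-hydroxy-2-[(1E,3S)-3-hydroxyoct-1-en-1-yl]-5-nitrocyclopentyl]hept-5-enoic acid | OC(=O)CCC/C=C\C[C@@H]1[C@@H](/C=C/[C@@H](O)CCCCC)CC(O)C1[N+](=O)[O-]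
F9 | step 4 | (5Z)-9-[(tert-butyldimethylsilyl)oxy]non-5-enoic acid | CC(C)(C)[Si](C)(C)OCCC/C=C\CCCC(=O)O
F10 | step 4 | methyl (5Z)-9-hydroxynon-5-enoate | COC(=O)CCC/C=C\CCCO
F11 | step 4 | methyl (5Z)-9-iodonon-5-enoate | COC(=O)CCC/C=C\CCCI
F12 | step 4 | methyl (5Z)-9-nitronon-5-enoate | COC(=O)CCC/C=C\CCC[N+](=O)[O-]
F13 | step 4 | methyl (5Z)-9-nitro-9-(phenylselanyl)non-5-enoate | COC(=O)CCC/C=C\CCC([Se]c1ccccc1)[N+](=O)[O-]
F14 | step 4 | methyl (5Z)-9-nitro-9-(phenylseleninyl)non-5-enoate | COC(=O)CCC/C=C\CCC([Se](=O)c1ccccc1)[N+](=O)[O-]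
F15 | step 11 | methyl (5Z)-7-[(1R,2R)-2-[(1E,3S)-3-acetoxyoct-1-en-1-yl]-5-oxocyclopentyl]hept-5-enoate | COC(=O)CCC/C=C\C[C@@H]1[C@@H](/C=C/[C@@H](OC(C)=O)CCCCC)CCC1=O
F16 | step 11 | methyl (5Z)-7-[(1R,5R)-5-[(1E,3S)-3-acetoxyoct-1-en-1-yl]-2-[(trimethylsilyl)oxy]cyclopent-2-en-1-yl]hept-5-enoate | COC(=O)CCC/C=C\C[C@@H]1[C@@H](/C=C/[C@@H](OC(C)=O)CCCCC)CC=C1O[Si](C)(C)C
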